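**Retrosynthetic overview**
1. Target 22 ⇐ aldehyde 20 (C1–C3 added by Takai iodo-olefination and Negishi ethynylation) ⇐ vinyl oxocane 17 ⇐ oxocanol 14 (C7–OH → C7–Cl with inversion; silyl group on O10 → acetate).
2. Oxocanol 14 ⇐ acyclic aldehyde 11 in one flask: O–C12 (with C13–Br) by bromoetherification, then C6–C7 by ring-closing alkoxyallylboration.
3. Enabling feature: the oxygen on C10 is 1,3 to C12, so a diisopropylsilylene bridging O10 and the future ring oxygen lets that oxygen reach C12 of the C12=C13 alkene through a six-membered O–Si–O10–C10–C11–C12 array; the same oxygen carries the C4–C6 allylboronate, which then meets the C7 aldehyde to close the oxocane (O, C6–C12).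
4. Aldehyde 11 ⇐ chlorohydrin 3 ((Z)-γ-chloroallylboration of (E)-hex-3-enal sets C9 and C10) + boronate alcohol 7 + i-Pr2SiCl2.
5. Ring order: the oxocane is the only ring and is formed in step 8.

Key step: step 8

Assumption: positions are numbered C1–C15 along the acetogenin chain (C6 and C12 carry the ring oxygen; Bpin = 4,4,5,5-tetramethyl-1,3,2-dioxaborolan-2-yl), and boronate alcohol 7 is taken as a commercial building block.

**Step 1**
Reactants: 1 (E)-hex-3-en-1-ol
Product: 2 (E)-hex-3-enal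
Conditions: Dess–Martin periodinane, NaHCO3, CH2Cl2, 0 °C; used crude
Reagents that add atoms: none
Why: Buffered Dess–Martin oxidation should give the β,γ-unsaturated aldehyde without moving the E alkene into conjugation, and no stereocentre is formed.

**Step 2**
Reactants: 2 (E)-hex-3-enal
Product: 3 (3S,4S,6E)-3-chloronona-1,6-dien-4-ol
Conditions: CH2=CHCH2Cl, LiN(c-C6H11)2, (+)-Ipc2BOMe, BF3·OEt2, Et2O, −95 °C; then 2; H2O2, aq. NaHCO3, 0 °C
Reagents that add atoms: allyl chloride, C=CCCl
Why: Asymmetric (Z)-γ-chloroallylboration (Brown-type allylboration) through a chair transition state should give the syn chlorohydrin, the Z geometry setting C9 relative to C10 and the (+)-Ipc2B reagent (from (−)-α-pinene) selecting the aldehyde face that makes C10 S.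

**Step 3**
Reactants: 3 (3S,4S,6E)-3-chloronona-1,6-dien-4-ol
Product: 5 (3S,4S,6E)-3-chloronon-6-ene-1,4-diol, via bis(9-BBN) adduct 4 (not isolated)
Conditions: 9-BBN (2.2 equiv), THF, 0 °C to rt; then H2O2, NaOAc, H2O, 0 °C
Reagents that add atoms: hydrogen peroxide, OO
Why: Hydroboration–oxidation with 9-BBN should take the monosubstituted vinyl group in preference to the 1,2-disubstituted alkene, and the near-neutral oxidation avoids epoxide closure of the chlorohydrin; no stereocentre is formed.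

**Step 4**
Reactants: 5 (3S,4S,6E)-3-chloronon-6-ene-1,4-diol
Product: 6 (3S,4S,6E)-3-chloro-4-hydroxynon-6-en-1-yl acetate
Conditions: AcCl, 2,4,6-collidine, CH2Cl2, −78 °C
Reagents that add atoms: acetyl chloride, CC(=O)Cl
Why: Low-temperature acylation with a hindered base should acetylate the primary hydroxyl and leave the secondary hydroxyl next to chlorine free.

**Step 5**
Reactants: 6 (3S,4S,6E)-3-chloro-4-hydroxynon-6-en-1-yl acetate; 7 (E)-3-(Bpin)prop-2-en-1-ol
Product: 9 (3S,4S,6E)-3-chloro-4-[({[(2E)-3-(Bpin)prop-2-en-1-yl]oxy}di(propan-2-yl)silyl)oxy]non-6-en-1-yl acetate, via chlorosilyl ether 8 (not isolated)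
Conditions: i-Pr2SiCl2, imidazole, CH2Cl2, 0 °C; then 7, rt
Reagents that add atoms: dichlorodi(propan-2-yl)silane, CC(C)[Si](Cl)(Cl)C(C)C
Why: Stepwise silylation (unsymmetrical silaketal formation) should work because the hindered secondary alcohol stops at the monochlorosilane, which the primary allylic alcohol 7 then captures.

**Step 6**
Reactants: 9 silaketal acetate
Product: 10 (3S,4S,6E)-3-chloro-4-[({[(2E)-3-(Bpin)prop-2-en-1-yl]oxy}di(propan-2-yl)silyl)oxy]non-6-en-1-ol
Conditions: K2CO3 (cat.), MeOH, 0 °C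
Reagents that add atoms: none
Why: Carbonate-catalysed methanolysis should remove the primary acetate while the diisopropylsilaketal and the pinacol boronate survive, and no alkoxide can form next to the C9 chloride because O10 is silylated.

**Step 7**
Reactants: 10 silaketal alcohol
Product: 11 (3S,4S,6E)-3-chloro-4-[({[(2E)-3-(Bpin)prop-2-en-1-yl]oxy}di(propan-2-yl)silyl)oxy]non-6-enal
Conditions: Dess–Martin periodinane, NaHCO3, CH2Cl2, 0 °C; used crude
Reagents that add atoms: none
Why: Dess–Martin oxidation tolerates the alkenylboronate and the silaketal, and the β-chloro aldehyde is carried on without chromatography to forestall loss of HCl.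

**Step 8**
Reactants: 11 silaketal aldehyde
Product: 14 (2S,3R,5S,6S,8R)-8-[(1S)-1-bromopropyl]-5-chloro-2-ethenyl-6-{[methoxydi(propan-2-yl)silyl]oxy}oxocan-3-ol, via bromo ether aldehyde 12 (not isolated), via allylboronate 13 (not isolated)
Conditions: NBS, MeOH (1.5 equiv), CH2Cl2, −40 °C; then 4 Å MS, [Ir(cod)(PPh2Me)2]PF6 (3 mol %, H2-activated), (S)-TRIP (10 mol %), toluene, 0 °C to rt; aq. NaHCO3
Reagents that add atoms: N-bromosuccinimide, O=C1CCC(=O)N1Br; methanol, CO
Why: Proposed new method: NBS forms the bromonium ion of the electron-rich C12=C13 alkene (the alkenylboronate is electron-poor), the C6 oxygen of the silaketal opens it at C12 through the six-membered O–Si–O10–C10–C11–C12 chair, and methanol takes over the silicon, which stays on O10 as a protecting group; the closest known reaction types are haloetherifications in which a silyl ether oxygen is the nucleophile and silicon is lost, and tethered silanol halo-etherifications. In the same flask the iridium hydride moves the alkenylboronate double bond to give the (E)-γ-alkoxyallylboronate 13, which adds to the C7 aldehyde through a chair transition state, a tandem known for six- and seven-membered 2-vinyl-3-hydroxy ethers and here asked to close the eight-membered ring. Ring closures: a transient six-membered ring by 6-exo attack of oxygen on the bromonium ion, and the oxocane by C6–C7 bond formation with the ether oxygen already in place. Stereocentres: C12 follows from the chair with the C9 chain and the alkene equatorial (10,12-syn), C13 from anti addition to the E alkene, C6 and C7 are anti because the allylboronate is E, and the aldehyde face that makes C7 R is addressed by the (S)-TRIP phosphoric acid (the antipode is used if the sense proves opposite). The step needs O6 to beat O10 and methanol for the bromonium ion (only O6 reaches C12 through a six-membered ring; O10 would need a four-membered or 5-endo closure) and needs a trans relation of the C6 and C12 side chains, which is why catalyst control is added to the uncertain substrate bias.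

**Step 9**
Reactants: 14 oxocan-3-ol
Product: 15 (2S,3S,5S,6S,8R)-8-[(1S)-1-bromopropyl]-3,5-dichloro-2-ethenyl-6-{[methoxydi(propan-2-yl)silyl]oxy}oxocane
Conditions: P(n-C8H17)3, CCl4, toluene, 70 °C
Reagents that add atoms: tetrachloromethane, ClC(Cl)(Cl)Cl
Why: Appel-type chlorination (alkoxyphosphonium formation, then SN2 by chloride) should invert C7 from R to S, as is usual for hindered ring alcohols next to an ether oxygen.

**Step 10**
Reactants: 15 silyl-protected dichloro oxocane
Product: 16 (2R,4S,5S,7S,8S)-2-[(1S)-1-bromopropyl]-5,7-dichloro-8-ethenyloxocan-4-ol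
Conditions: HF·pyridine, THF, 0 °C to rt
Reagents that add atoms: none
Why: Fluoride-mediated Si–O cleavage under acidic conditions should free the C10 hydroxyl without generating an alkoxide that could displace the neighbouring C9 chloride.

**Step 11**
Reactants: 16 oxocan-4-ol
Product: 17 (2R,4S,5S,7S,8S)-2-[(1S)-1-bromopropyl]-5,7-dichloro-8-ethenyloxocan-4-yl acetate
Conditions: Ac2O, pyridine, DMAP (cat.), CH2Cl2, 0 °C
Reagents that add atoms: acetic anhydride, CC(=O)OC(C)=O
Why: DMAP-catalysed acylation of the secondary alcohol is mild enough to leave the alkyl halides untouched.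

**Step 12**
Reactants: 17 vinyl oxocane acetate
Product: 19 (2R,4S,5S,7S,8S)-2-[(1S)-1-bromopropyl]-5,7-dichloro-8-(2-hydroxyethyl)oxocan-4-yl acetate, via alkylborane 18 (not isolated)
Conditions: 9-BBN, THF, 0 °C to rt; then H2O2, NaOAc, H2O, 0 °C
Reagents that add atoms: hydrogen peroxide, OO
Why: Hydroboration–oxidation should hydrate the only alkene at its terminal carbon, and the buffered oxidation spares the acetate and the halides.

**Step 13**
Reactants: 19 primary alcohol
Product: 20 (2R,4S,5S,7S,8S)-2-[(1S)-1-bromopropyl]-5,7-dichloro-8-(2-oxoethyl)oxocan-4-yl acetate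
Conditions: Dess–Martin periodinane, NaHCO3, CH2Cl2, 0 °C
Reagents that add atoms: none
Why: Dess–Martin oxidation gives the β-alkoxy aldehyde under neutral conditions that do not epimerise C6 or eliminate the ring oxygen.

**Step 14**
Reactants: 20 aldehyde
Product: 21 (2R,4S,5S,7S,8S)-2-[(1S)-1-bromopropyl]-5,7-dichloro-8-[(2E)-3-iodoprop-2-en-1-yl]oxocan-4-yl acetate
Conditions: CrCl2, CHI3, THF, 0 °C
Reagents that add atoms: iodoform, IC(I)I
Why: Takai olefination should give the E alkenyl iodide, and CrCl2 does not reduce unactivated secondary alkyl halides at this temperature.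

**Step 15**
Reactants: 21 (E)-alkenyl iodide
Product: 22 (2R,4S,5S,7S,8S)-2-[(1S)-1-bromopropyl]-5,7-dichloro-8-[(2E)-pent-2-en-4-yn-1-yl]oxocan-4-yl acetate (target)
Conditions: HC≡CMgBr, ZnBr2, THF, 0 °C; then 21, Pd(PPh3)4 (5 mol %), rt
Reagents that add atoms: ethynylmagnesium bromide, C#C[Mg]Br
Why: Negishi coupling of the alkenyl iodide with ethynylzinc bromide should proceed with retention of the E geometry, and the zinc acetylide attacks neither the acetate nor the alkyl halides.

**Compound list**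
1 | (E)-hex-3-en-1-ol | CC/C=C/CCO | starting material
2 | (E)-hex-3-enal | CC/C=C/CC=O | intermediate
3 | (3S,4S,6E)-3-chloronona-1,6-dien-4-ol | C=C[C@H](Cl)[C@@H](O)C/C=C/CC | intermediate
4 | 9-[(3S,4S,6E)-4-(9-borabicyclo[3.3.1]nonan-9-yloxy)-3-chloronon-6-en-1-yl]-9-borabicyclo[3.3.1]nonane | C1CC2CCCC(C1)B2CC[C@H](Cl)[C@@H](OB1C2CCCC1CCC2)C/C=C/CC | intermediate (not isolated)
5 | (3S,4S,6E)-3-chloronon-6-ene-1,4-diol | OCC[C@H](Cl)[C@@H](O)C/C=C/CC | intermediate
6 | (3S,4S,6E)-3-chloro-4-hydroxynon-6-en-1-yl acetate | CC(=O)OCC[C@H](Cl)[C@@H](O)C/C=C/CC | intermediate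
7 | (E)-3-(4,4,5,5-tetramethyl-1,3,2-dioxaborolan-2-yl)prop-2-en-1-ol | OC/C=C/B1OC(C)(C)C(C)(C)O1 | starting material
8 | (3S,4S,6E)-3-chloro-4-{[chlorodi(propan-2-yl)silyl]oxy}non-6-en-1-yl acetate | CC(=O)OCC[C@H](Cl)[C@@H](O[Si](Cl)(C(C)C)C(C)C)C/C=C/CC | intermediate (not isolated)
9 | (3S,4S,6E)-3-chloro-4-[({[(2E)-3-(Bpin)prop-2-en-1-yl]oxy}di(propan-2-yl)silyl)oxy]non-6-en-1-yl acetate | CC(=O)OCC[C@H](Cl)[C@@H](O[Si](C(C)C)(C(C)C)OC/C=C/B1OC(C)(C)C(C)(C)O1)C/C=C/CC | intermediate
10 | (3S,4S,6E)-3-chloro-4-[({[(2E)-3-(Bpin)prop-2-en-1-yl]oxy}di(propan-2-yl)silyl)oxy]non-6-en-1-ol | OCC[C@H](Cl)[C@@H](O[Si](C(C)C)(C(C)C)OC/C=C/B1OC(C)(C)C(C)(C)O1)C/C=C/CC | intermediate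
11 | (3S,4S,6E)-3-chloro-4-[({[(2E)-3-(Bpin)prop-2-en-1-yl]oxy}di(propan-2-yl)silyl)oxy]non-6-enal | O=CC[C@H](Cl)[C@@H](O[Si](C(C)C)(C(C)C)OC/C=C/B1OC(C)(C)C(C)(C)O1)C/C=C/CC | intermediate
12 | (3S,4S,6R,7S)-7-bromo-3-chloro-4-{[methoxydi(propan-2-yl)silyl]oxy}-6-{[(2E)-3-(Bpin)prop-2-en-1-yl]oxy}nonanal | O=CC[C@H](Cl)[C@@H](O[Si](C(C)C)(C(C)C)OC)C[C@@H](OC/C=C/B1OC(C)(C)C(C)(C)O1)[C@@H](Br)CC | intermediate (not isolated)
13 | (3S,4S,6R,7S)-7-bromo-3-chloro-4-{[methoxydi(propan-2-yl)silyl]oxy}-6-{[(1E)-3-(Bpin)prop-1-en-1-yl]oxy}nonanal | O=CC[C@H](Cl)[C@@H](O[Si](C(C)C)(C(C)C)OC)C[C@@H](O/C=C/CB1OC(C)(C)C(C)(C)O1)[C@@H](Br)CC | intermediate (not isolated)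
14 | (2S,3R,5S,6S,8R)-8-[(1S)-1-bromopropyl]-5-chloro-2-ethenyl-6-{[methoxydi(propan-2-yl)silyl]oxy}oxocan-3-ol | C=C[C@@H]1O[C@@H]([C@@H](Br)CC)C[C@H](O[Si](C(C)C)(C(C)C)OC)[C@@H](Cl)C[C@H]1O | intermediate
15 | (2S,3S,5S,6S,8R)-8-[(1S)-1-bromopropyl]-3,5-dichloro-2-ethenyl-6-{[methoxydi(propan-2-yl)silyl]oxy}oxocane | C=C[C@@H]1O[C@@H]([C@@H](Br)CC)C[C@H](O[Si](C(C)C)(C(C)C)OC)[C@@H](Cl)C[C@@H]1Cl | intermediate
16 | (2R,4S,5S,7S,8S)-2-[(1S)-1-bromopropyl]-5,7-dichloro-8-ethenyloxocan-4-ol | C=C[C@@H]1O[C@@H]([C@@H](Br)CC)C[C@H](O)[C@@H](Cl)C[C@@H]1Cl | intermediate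
17 | (2R,4S,5S,7S,8S)-2-[(1S)-1-bromopropyl]-5,7-dichloro-8-ethenyloxocan-4-yl acetate | C=C[C@@H]1O[C@@H]([C@@H](Br)CC)C[C@H](OC(C)=O)[C@@H](Cl)C[C@@H]1Cl | intermediate
18 | (2R,4S,5S,7S,8S)-8-[2-(9-borabicyclo[3.3.1]nonan-9-yl)ethyl]-2-[(1S)-1-bromopropyl]-5,7-dichlorooxocan-4-yl acetate | C1CC2CCCC(C1)B2CC[C@@H]1O[C@@H]([C@@H](Br)CC)C[C@H](OC(C)=O)[C@@H](Cl)C[C@@H]1Cl | intermediate (not isolated)
19 | (2R,4S,5S,7S,8S)-2-[(1S)-1-bromopropyl]-5,7-dichloro-8-(2-hydroxyethyl)oxocan-4-yl acetate | OCC[C@@H]1O[C@@H]([C@@H](Br)CC)C[C@H](OC(C)=O)[C@@H](Cl)C[C@@H]1Cl | intermediate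
20 | (2R,4S,5S,7S,8S)-2-[(1S)-1-bromopropyl]-5,7-dichloro-8-(2-oxoethyl)oxocan-4-yl acetate | O=CC[C@@H]1O[C@@H]([C@@H](Br)CC)C[C@H](OC(C)=O)[C@@H](Cl)C[C@@H]1Cl | intermediate
21 | (2R,4S,5S,7S,8S)-2-[(1S)-1-bromopropyl]-5,7-dichloro-8-[(2E)-3-iodoprop-2-en-1-yl]oxocan-4-yl acetate | I/C=C/C[C@@H]1O[C@@H]([C@@H](Br)CC)C[C@H](OC(C)=O)[C@@H](Cl)C[C@@H]1Cl | intermediate
22 | (2R,4S,5S,7S,8S)-2-[(1S)-1-bromopropyl]-5,7-dichloro-8-[(2E)-pent-2-en-4-yn-1-yl]oxocan-4-yl acetate | C#C/C=C/C[C@@H]1O[C@@H]([C@@H](Br)CC)C[C@H](OC(C)=O)[C@@H](Cl)C[C@@H]1Cl | target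

**Totals**
Total step count: 15. Longest linear sequence: 15 steps, from (E)-hex-3-en-1-ol 1.

**Steps most likely to fail**

1. Step 8 (bears the label). The silaketal oxygen may lose the race for the bromonium ion to methanol or to a 5-endo closure by O10, or silicon may not be released cleanly. The eight-membered allylboration may be slow enough for the β-chloro aldehyde to lose HCl, or it may take the wrong aldehyde face despite the catalyst. The fallback uses known reaction types only, sets out from 11 and comes back at 16, and makes the two bonds in separate operations. The iridium-catalysed isomerisation–allylboration is run alone within the silicon tether to give the cyclic silaketal alcohol (4S,5R,7S,8S)-7-chloro-4-ethenyl-8-[(2E)-pent-2-en-1-yl]-2,2-di(propan-2-yl)-1,3,2-dioxasilocan-5-ol F1. Its hydroxyl is replaced with inversion (P(n-C8H17)3, CCl4) to give (4S,5S,7S,8S)-5,7-dichloro-4-ethenyl-8-[(2E)-pent-2-en-1-yl]-2,2-di(propan-2-yl)-1,3,2-dioxasilocane F2. HF·pyridine then frees (3S,4S,6S,7S,9E)-4,6-dichlorododeca-1,9-diene-3,7-diol F3. The oxocane is closed by direct bromoetherification of the C6 hydroxyl onto the E alkene with BDSB (Et2SBr·SbCl5Br) or TBCO, the biomimetic closure of lauthisane-type bromo ethers, to give 16. The C10 hydroxyl, flanked by chlorine and able to reach the bromonium ion only in a 5-endo mode, is expected to be the slower competitor, and C12/C13 diastereomers would have to be separated.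

2. Step 9. In the activated C7 alcohol the neighbouring ring oxygen may participate (retention or ring contraction through an epoxonium ion), and elimination toward the diene may compete at 70 °C. The fallback sets out from 14 and comes back at 15; it separates activation from displacement. The alcohol is converted at −20 °C (ClCH2SO2Cl, pyridine) into (2S,3R,5S,6S,8R)-8-[(1S)-1-bromopropyl]-5-chloro-2-ethenyl-6-{[methoxydi(propan-2-yl)silyl]oxy}oxocan-3-yl chloromethanesulfonate F4. The isolated sulfonate is then displaced with a large excess of LiCl in DMF at room temperature, so that external chloride can outrun participation.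

3. Step 3. The γ-chloroalkylborane may lose chloride by 1,3-elimination to a cyclopropane, the minor regioisomeric borane may undergo β-elimination, and the chlorohydrin may close to the epoxide during oxidation. The fallback sets out from 3 and comes back at 5; it avoids boron. A nitrite-modified, aldehyde-selective Wacker-type oxidation of the terminal alkene (PdCl2(PhCN)2, CuCl2, AgNO2, O2, t-BuOH/MeNO2) gives the aldehyde as its lactol (4S,5S)-4-chloro-5-[(2E)-pent-2-en-1-yl]oxolan-2-ol F5, which NaBH4 in MeOH at 0 °C reduces to diol 5.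

**Further compounds**
F1 | step 8 | (4S,5R,7S,8S)-7-chloro-4-ethenyl-8-[(2E)-pent-2-en-1-yl]-2,2-di(propan-2-yl)-1,3,2-dioxasilocan-5-ol | C=C[C@@H]1O[Si](C(C)C)(C(C)C)O[C@@H](C/C=C/CC)[C@@H](Cl)C[C@H]1O
F2 | step 8 | (4S,5S,7S,8S)-5,7-dichloro-4-ethenyl-8-[(2E)-pent-2-en-1-yl]-2,2-di(propan-2-yl)-1,3,2-dioxasilocane | C=C[C@@H]1O[Si](C(C)C)(C(C)C)O[C@@H](C/C=C/CC)[C@@H](Cl)C[C@@H]1Cl
F3 | step 8 | (3S,4S,6S,7S,9E)-4,6-dichlorododeca-1,9-diene-3,7-diol | C=C[C@H](O)[C@@H](Cl)C[C@H](Cl)[C@@H](O)C/C=C/CC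
F4 | step 9 | (2S,3R,5S,6S,8R)-8-[(1S)-1-bromopropyl]-5-chloro-2-ethenyl-6-{[methoxydi(propan-2-yl)silyl]oxy}oxocan-3-yl chloromethanesulfonate | C=C[C@@H]1O[C@@H]([C@@H](Br)CC)C[C@H](O[Si](C(C)C)(C(C)C)OC)[C@@H](Cl)C[C@H]1OS(=O)(=O)CCl
F5 | step 3 | (4S,5S)-4-chloro-5-[(2E)-pent-2-en-1-yl]oxolan-2-ol | OC1C[C@H](Cl)[C@H](C/C=C/CC)O1
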